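A small charge of protic impurity need not hold you up: doubled along with the starting material from epsilon to theta, it moves the target reading at 6.00 h from 19.5% to 17.7%, so follow the temperature.

| flask | starting material | reagent | protic impurity | temperature | remark | time |
|---|---|---|---|---|---|---|
| epsilon | 0.31 M | 0.775 M | 0.031 M | −8 °C | run made earlier |  |
| eta | 0.31 M | 0.775 M | 0.12 M | 20 °C | run made earlier |  |
| theta | 0.62 M | 0.775 M | 0.062 M | −8 °C | run made earlier |  |
| green | 0.31 M | 0.775 M | 0.0620 M | −20 °C |  | 12 h |
| blue | 0.31 M | 0.775 M | 0.0620 M | 30 °C |  | 12 h |
| grey | 0.31 M | 0.775 M | 0.0620 M |  | at 30 °C until 6.0 h, from then on at −20 °C | 12 h |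
| ochre | 0.31 M | 0.775 M | 0.0620 M | 5 °C |  | 12 h |

- epsilon (time / h: target / %): 0.500: 3.7; 0.667: 4.7; 1.00: 6.4; 1.33: 8.7; 2.00: 11.9; 3.00: 15.3; 6.00: 19.5
- eta (time / min: target / %): 12.0: 8.4; 25.0: 8.7; 30.0: 7.9; 50.0: 5.9; 60.0: 5.3; 80.0: 4.0
- theta (time / h: target / %): 0.500: 3.4; 1.33: 8.5; 2.00: 11.1; 3.00: 14.7; 6.00: 17.7

(readings scatter by 0.5 percentage points)

- the earlier runs were read with a standard deviation of 0.5 percentage points

- the flask with the highest amount of target, in percent of the starting material charged ("all alike" if they lie within 1.5 percentage points) (green / blue / grey / ochre / all alike)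
- final target, as a percentage of the starting material charged, in green
- final target, as a percentage of the starting material charged, in blue
- final target, as a percentage of the starting material charged, in grey
- final target, as a percentage of the starting material charged, in ochre

When does target peak? Starting material and reagent make it, and eta shows it being lost again, so a curve can have a maximum, as in any consecutive reaction. Eta's highest reading comes at 25.0 min at 20 °C. Epsilon is still rising at its last reading, 6.00 h at −8 °C, so that time is a lower limit. Take the same factor per degree between these two and the peak time becomes 3.14 times epsilon's in green, 18.8 h. In ochre it is 1.74 h, in blue 0.161 h.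

Which flasks pass it? Green's time over its peak time is 0.638; call this ratio the clock number. Ochre stands at 6.90 and blue at 74.7. Green therefore stops on the rise, while ochre has gone past.

How much survives the peak? Eta's fall gives target a life of 73.5 min, and I stretch it by the same factor. Blue then sits through 25.1 lives, too many to leave a readable amount. Grey has 12.7 behind it at the change, and cooling slows a clock already past its peak. Ochre has 2.01 lives, which leaves 1.17% to 2.61%, from peaks like eta's and epsilon's. Green's clock number falls on epsilon at 3.83 h, so my reckoning puts green between 15.3% and 19.5%, above the estimate for ochre, and so the highest flask on this estimate.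

The forecast gave green, with 14.5% in green, 0% in blue, 0% in grey and 1.2% in ochre: “slow but selective, and the target survives”.

The flask gives green as the highest: green 16.8%, blue 0%, grey 0%, ochre 1.32%.

    reagent + target → over-reaction product (k = 0.0258 M⁻¹ h⁻¹, Ea = 62.0 kJ mol⁻¹)
    starting material + protic impurity → quenched substrate (k = 0.305 M⁻¹ h⁻¹, Ea = 55.0 kJ mol⁻¹)
    starting material + reagent → target (k = 0.0298 M⁻¹ h⁻¹, Ea = 59.0 kJ mol⁻¹)
    starting material → side product (k = 0.0226 h⁻¹, Ea = 87.0 kJ mol⁻¹)
    (constants at −20 °C)

Green's clock number of 0.638 says the rise is unfinished, and at 12.0 h green makes target 3.48 times faster than it uses it up. Left until 120 h, a clock number of 6.38, green holds 8.79% instead of 16.8%, so part of the target in green stands because the flask is stopped at the time given. Left until 20 h, green has a clock number of 1.06, just beyond epsilon's last reading, which suggests about 19.5%; the computed flask holds 20.9%.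

The data were computed with constants of no real substance; scatter was added.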